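The C3–C3a bond and the exocyclic carbonyl carbon on C3 of dihydrofuran ring B are read as the C4a–C4 unit of a (2S)-flavanone whose C4 has been extruded from the ring. A single photochemical Wolff rearrangement of a 3-diazoflavanone forms C3–C3a and contracts the pyranone to ring B on benzo ring A. Amine capture of the ketene and equilibration then set C3 trans to the ring C aryl on C2. The precursor is the 6-bromo-3-diazoflavanone with benzyl-protected ring C, in the spatial arrangement of the (2S)-flavanone. Rings D and E are the same 2,4-dihydroxyphenyl ketone, so both are introduced together from one aryl Grignard reagent.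

Key step: step 3

Assumption: the sense of induction of t-BuPyOx with chromones is taken to follow that with cyclic enones, which assigns (R)-t-BuPyOx to the 2S series; the antipodal ligand serves if the sense proves opposite.

Step 1
Reactants: 1 6-bromochromone; 2 4-(benzyloxy)phenylboronic acid
Product: 3 (2S)-2-[4-(benzyloxy)phenyl]-6-bromochroman-4-one
Conditions: Pd(OCOCF3)2 (5 mol %), (R)-t-BuPyOx [(R)-4-tert-butyl-2-(pyridin-2-yl)-4,5-dihydrooxazole] (6 mol %), NH4PF6 (30 mol %), H2O (5 equiv), ClCH2CH2Cl, 60 °C
Reagents that add atoms: none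
Why: Enantioselective conjugate addition of an arylboronic acid to a chromone under cationic divalent palladium and pyridine-oxazoline catalysis: the aryl–palladium species inserts the C2=C3 bond on the enone face left open by the tert-butyl group of the ligand, which sets C2 as S, and the palladium enolate is protonated by water, so no zerovalent palladium should arise to attack the C6 bromide.

Step 2
Reactants: 3 (2S)-2-[4-(benzyloxy)phenyl]-6-bromochroman-4-one
Product: 5 (2R)-2-[4-(benzyloxy)phenyl]-6-bromo-3-diazochroman-4-one, via 3-trifluoroacetyl flavanone 4 (not isolated)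
Conditions: LiN(SiMe3)2, THF, −78 °C; CF3CO2CH2CF3, −78 °C, 10 min; cold dilute aq HCl; then p-ABSA, Et3N, H2O (1 equiv), MeCN, 0 °C to rt
Reagents that add atoms: 4-acetamidobenzenesulfonyl azide (p-ABSA), CC(=O)Nc1ccc(cc1)S(=O)(=O)N=[N+]=[N-]
Why: Detrifluoroacetylative diazo transfer (a Regitz-type transfer to an activated ketone): the lithium enolate is formed and C-acylated at −78 °C before it can open to the chalcone by retro-oxa-Michael reaction, the doubly stabilised diketonate of 4 then takes the diazo group from the sulfonyl azide with loss of the trifluoroacetyl group as the N-acyl sulfonamide, and C2 is untouched (its descriptor changes from S to R only because C3 now outranks the aryl group).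

Step 3
Reactants: 5 (2R)-2-[4-(benzyloxy)phenyl]-6-bromo-3-diazochroman-4-one; 6 N,O-dimethylhydroxylamine hydrochloride
Product: 10 (2S,3S)-2-[4-(benzyloxy)phenyl]-5-bromo-N-methoxy-N-methyl-2,3-dihydro-1-benzofuran-3-carboxamide, via N,O-dimethylhydroxylamine 7 (not isolated), via ketene 8 (not isolated), via cis amide 9 (not isolated)
Conditions: 6, K2CO3, THF, rt, filtered solution of 7 (5 equiv) added to 5; hν (365 nm LED), dry THF, 0 °C; then KOt-Bu (0.2 equiv), 0 °C to rt
Reagents that add atoms: none
Why: Direct excitation of the ring-locked s-cis α-diazo ketone should expel N2 in concert with a 1,2-shift of the ring A carbon C4a from the carbonyl carbon C4 to the diazo carbon C3, which gives ketene 8; amine 7 adds to the ketene and the amide enol tautomerises to the amide. The closest known reaction type is the photochemical Wolff ring contraction of cyclic α-diazo ketones with capture of the ketene by an amine. Ring B is closed not by attack of a nucleophile on an electrophile but by contraction of the six-membered pyranone through this 1,2-aryl shift, the former C4 leaving the ring as the exocyclic amide carbon and the new ring bond being C3–C3a. The new stereocenter C3 is set when the enol is protonated, and any kinetic cis amide 9 is equilibrated through the amide enolate by catalytic KOt-Bu, so C3 is under thermodynamic control by the fixed C2 center with its ring C aryl, and the trans amide is expected. The step needs the shift of C4a to win over a 1,2-hydride shift of H-2 in a free carbene, which would lead to the flavone; the enforced s-cis geometry, the use of light without metal catalyst or triplet sensitiser, and the fact that C4a is the only group on C4 able to migrate should secure this, while 365 nm light leaves the aryl bromide and the benzyl ether alone. C2 should keep its configuration during the equilibration, because loss of the ring oxygen from a C3 enolate would be the reverse of a 5-endo-trig closure.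

Step 4
Reactants: 10 (2S,3S)-2-[4-(benzyloxy)phenyl]-5-bromo-N-methoxy-N-methyl-2,3-dihydro-1-benzofuran-3-carboxamide; 11 N-methoxy-N-methylacrylamide
Product: 12 (2S,3S)-2-[4-(benzyloxy)phenyl]-N-methoxy-5-[(1E)-3-[methoxy(methyl)amino]-3-oxoprop-1-en-1-yl]-N-methyl-2,3-dihydro-1-benzofuran-3-carboxamide
Conditions: Pd(OAc)2 (5 mol %), P(o-tol)3 (12 mol %), Et3N, DMF, 100 °C
Reagents that add atoms: none
Why: Mizoroki–Heck reaction: oxidative addition of zerovalent palladium into the C5–Br bond, syn insertion of the acrylamide and syn β-hydride elimination should give the E-configured cinnamoyl Weinreb amide, while Et3N is too weak a base to enolise the C3 amide, so both stereocenters stay as they are.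

Step 5
Reactants: 13 4-bromoresorcinol
Product: 14 2,4-bis(benzyloxy)-1-bromobenzene
Conditions: BnBr (2.3 equiv), K2CO3, DMF, 60 °C
Reagents that add atoms: benzyl bromide, BrCc1ccccc1
Why: Williamson ether synthesis: both phenoxides of 13 are benzylated by SN2 displacement, which masks the future ring D and ring E hydroxyl groups as the same ethers that already protect ring C.

Step 6
Reactants: 12 (2S,3S)-2-[4-(benzyloxy)phenyl]-N-methoxy-5-[(1E)-3-[methoxy(methyl)amino]-3-oxoprop-1-en-1-yl]-N-methyl-2,3-dihydro-1-benzofuran-3-carboxamide; 14 2,4-bis(benzyloxy)-1-bromobenzene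
Product: 16 (2E)-1-[2,4-bis(benzyloxy)phenyl]-3-[(2S,3S)-3-[2,4-bis(benzyloxy)benzoyl]-2-[4-(benzyloxy)phenyl]-2,3-dihydro-1-benzofuran-5-yl]prop-2-en-1-one, via arylmagnesium bromide 15 (not isolated)
Conditions: 14 (4.5 equiv), Mg turnings, I2 (cat.), THF, 50 °C; then 12, THF, 0 °C to rt; cold 1 M HCl
Reagents that add atoms: none
Why: Twofold Weinreb ketone synthesis: the aryl Grignard reagent adds once to each amide (1,2-addition at the cinnamoyl amide) to give N,O-chelated magnesium hemiaminals that resist a second addition and collapse to the two ketones only on acidic work-up, which installs rings D and E together, while C3 keeps the trans arrangement, which is also the thermodynamic one.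

Step 7
Reactants: 16 (2E)-1-[2,4-bis(benzyloxy)phenyl]-3-[(2S,3S)-3-[2,4-bis(benzyloxy)benzoyl]-2-[4-(benzyloxy)phenyl]-2,3-dihydro-1-benzofuran-5-yl]prop-2-en-1-one
Product: 17 3-[(2S,3S)-3-(2,4-dihydroxybenzoyl)-2-(4-hydroxyphenyl)-2,3-dihydro-1-benzofuran-5-yl]-1-(2,4-dihydroxyphenyl)propan-1-one (CNP0136359.1)
Conditions: H2 (1 atm), 10% Pd/C, EtOAc–MeOH, rt, stopped after uptake of six equivalents of H2
Reagents that add atoms: none
Why: Heterogeneous catalytic hydrogenation: the five benzyl ethers are cleaved by hydrogenolysis and the enone C=C bond is saturated in the same operation, while the hydrogen-bonded 2-hydroxyaryl ketones and the cyclic C2–O1 ether should react only slowly at 1 atm and room temperature, so neither stereocenter is touched.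

Compound list
1 | 6-bromochromone (6-bromo-4H-chromen-4-one) | O=c1ccoc2ccc(Br)cc12 | starting material
2 | 4-(benzyloxy)phenylboronic acid | OB(O)c1ccc(OCc2ccccc2)cc1 | starting material
3 | (2S)-2-[4-(benzyloxy)phenyl]-6-bromochroman-4-one | O=C1c2cc(Br)ccc2O[C@H](c2ccc(OCc3ccccc3)cc2)C1 | intermediate
4 | (2S)-2-[4-(benzyloxy)phenyl]-6-bromo-3-(trifluoroacetyl)chroman-4-one (largely enolised, C3 not defined) | O=C1c2cc(Br)ccc2O[C@H](c2ccc(OCc3ccccc3)cc2)C1C(=O)C(F)(F)F | intermediate
5 | (2R)-2-[4-(benzyloxy)phenyl]-6-bromo-3-diazochroman-4-one (same spatial arrangement at C2 as in 3) | O=C1c2cc(Br)ccc2O[C@H](c2ccc(OCc3ccccc3)cc2)C1=[N+]=[N-] | intermediate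
6 | N,O-dimethylhydroxylamine hydrochloride | CNOC.Cl | starting material
7 | N,O-dimethylhydroxylamine | CNOC | intermediate
8 | [(2R)-2-[4-(benzyloxy)phenyl]-5-bromo-1-benzofuran-3(2H)-ylidene]methanone (ketene) | Brc1ccc2c(c1)C(=C=O)[C@@H](c1ccc(OCc3ccccc3)cc1)O2 | intermediate
9 | (2S,3R)-2-[4-(benzyloxy)phenyl]-5-bromo-N-methoxy-N-methyl-2,3-dihydro-1-benzofuran-3-carboxamide (cis) | Brc1ccc2c(c1)[C@@H](C(=O)N(C)OC)[C@@H](c1ccc(OCc3ccccc3)cc1)O2 | intermediate
10 | (2S,3S)-2-[4-(benzyloxy)phenyl]-5-bromo-N-methoxy-N-methyl-2,3-dihydro-1-benzofuran-3-carboxamide (trans) | Brc1ccc2c(c1)[C@H](C(=O)N(C)OC)[C@@H](c1ccc(OCc3ccccc3)cc1)O2 | intermediate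
11 | N-methoxy-N-methylacrylamide | C=CC(=O)N(C)OC | starting material
12 | (2S,3S)-2-[4-(benzyloxy)phenyl]-N-methoxy-5-[(1E)-3-[methoxy(methyl)amino]-3-oxoprop-1-en-1-yl]-N-methyl-2,3-dihydro-1-benzofuran-3-carboxamide | CON(C)C(=O)/C=C/c1ccc2c(c1)[C@H](C(=O)N(C)OC)[C@@H](c1ccc(OCc3ccccc3)cc1)O2 | intermediate
13 | 4-bromoresorcinol (4-bromobenzene-1,3-diol) | Oc1ccc(Br)c(O)c1 | starting material
14 | 2,4-bis(benzyloxy)-1-bromobenzene | Brc1ccc(OCc2ccccc2)cc1OCc1ccccc1 | intermediate
15 | [2,4-bis(benzyloxy)phenyl]magnesium bromide | Br[Mg]c1ccc(OCc2ccccc2)cc1OCc1ccccc1 | intermediate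
16 | (2E)-1-[2,4-bis(benzyloxy)phenyl]-3-[(2S,3S)-3-[2,4-bis(benzyloxy)benzoyl]-2-[4-(benzyloxy)phenyl]-2,3-dihydro-1-benzofuran-5-yl]prop-2-en-1-one | O=C(/C=C/c1ccc2c(c1)[C@H](C(=O)c1ccc(OCc3ccccc3)cc1OCc1ccccc1)[C@@H](c1ccc(OCc3ccccc3)cc1)O2)c1ccc(OCc2ccccc2)cc1OCc1ccccc1 | intermediate
17 | 3-[(2S,3S)-3-(2,4-dihydroxybenzoyl)-2-(4-hydroxyphenyl)-2,3-dihydro-1-benzofuran-5-yl]-1-(2,4-dihydroxyphenyl)propan-1-one | O=C(CCc1ccc2c(c1)[C@H](C(=O)c1ccc(O)cc1O)[C@@H](c1ccc(O)cc1)O2)c1ccc(O)cc1O | target

Total step count: 7. Longest linear sequence: 6 steps (steps 1, 2, 3, 4, 6 and 7); step 5 prepares the aryl bromide for step 6.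

Steps most likely to fail

Step 3. After loss of N2 a free carbene may form and undergo a 1,2-hydride shift from C2, or the ketene may be captured inefficiently, so the ring contraction may not dominate. The fallback sets out from flavanone 3 and contracts the ring oxidatively instead of photochemically. PhI(OAc)2 and H2SO4 in HC(OMe)3 should attack C3 of the enol ether anti to the C2 aryl, and departure of iodobenzene with 1,2-shift of the anti-periplanar ring A carbon should give methyl (2S,3S)-2-[4-(benzyloxy)phenyl]-5-bromo-2,3-dihydro-1-benzofuran-3-carboxylate F1. The electron-rich ring C could compete as the migrating group, which is why this is the fallback and not the main route. AlMe3-mediated aminolysis of F1 with 6 returns to the route at 10.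

Step 2. The enolate may open by retro-oxa-Michael reaction before or after acylation, which would erode the C2 configuration, or C-acylation may stay incomplete. The fallback sets out from 3 and avoids the enolate: nitrosation through the enol with isoamyl nitrite and HCl at 0 °C should give (2R)-2-[4-(benzyloxy)phenyl]-6-bromo-3-(hydroxyimino)chroman-4-one F2. A Forster reaction of F2 with chloramine (aq NH3, NaOCl, NaOH, 0 °C) then converts the oxime into the diazo group and returns to the route at 5.

Step 6. The basic Grignard reagent may enolise the hindered C3 amide or add incompletely there, or add in conjugate fashion to the cinnamoyl amide, so the twofold addition may stall at mixed products. The fallback uncouples the two additions and sets out from 10. A single addition of 15 to 10, with the aryl bromide as a spectator, should give [(2S,3S)-2-[4-(benzyloxy)phenyl]-5-bromo-2,3-dihydro-1-benzofuran-3-yl][2,4-bis(benzyloxy)phenyl]methanone F3. Addition of 15 to 11 with acidic quench should give 1-[2,4-bis(benzyloxy)phenyl]prop-2-en-1-one F4. A Mizoroki–Heck reaction of F3 with F4 (Pd(OAc)2, P(o-tol)3, Et3N, DMF) returns to the route at 16.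

Further compounds
F1 | step 3 | methyl (2S,3S)-2-[4-(benzyloxy)phenyl]-5-bromo-2,3-dihydro-1-benzofuran-3-carboxylate | Brc1ccc2c(c1)[C@H](C(=O)OC)[C@@H](c1ccc(OCc3ccccc3)cc1)O2
F2 | step 2 | (2R)-2-[4-(benzyloxy)phenyl]-6-bromo-3-(hydroxyimino)chroman-4-one | O=C1c2cc(Br)ccc2O[C@H](c2ccc(OCc3ccccc3)cc2)C1=NO
F3 | step 6 | [(2S,3S)-2-[4-(benzyloxy)phenyl]-5-bromo-2,3-dihydro-1-benzofuran-3-yl][2,4-bis(benzyloxy)phenyl]methanone | Brc1ccc2c(c1)[C@H](C(=O)c1ccc(OCc3ccccc3)cc1OCc1ccccc1)[C@@H](c1ccc(OCc3ccccc3)cc1)O2
F4 | step 6 | 1-[2,4-bis(benzyloxy)phenyl]prop-2-en-1-one | C=CC(=O)c1ccc(OCc2ccccc2)cc1OCc1ccccc1
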